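I began with substrate. In the new flask, reagent stood at 1.80 equiv, so substrate was the limiting reagent, and I wrote its balance in fractions of the charge, with a for substrate left, p for target, e for isomer of the product and u for whatever the chromatographic readings did not show:

a + p + e + u = 1

| flask | substrate | reagent | catalyst | remark | time |
|---|---|---|---|---|---|
| teal | 0.40 M | 1.8 equiv | 3.4 mol% | run made earlier |  |
| violet | 0.40 M | 1.8 equiv | 7.5 mol% | run made earlier |  |
| amber | 0.80 M | 1.8 equiv | 5 mol% | run made earlier |  |
| flask | 0.40 M | 1.80 equiv | 5 mol% |  | 2.0 h |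

| run | time / min | target / % | isomer of the product / % |
|---|---|---|---|
| teal | 10.0 | 22.0 | 25.9 |
| teal | 25.0 | 21.2 | 26.5 |
| teal | 50.0 | 21.6 | 25.5 |
| teal | 80.0 | 21.8 | 25.5 |
| violet | 20.0 | 22.3 | 27.1 |
| violet | 40.0 | 22.1 | 26.6 |
| violet | 50.0 | 21.7 | 25.6 |
| violet | 80.0 | 20.9 | 25.1 |
| amber | 20.0 | 28.7 | 33.8 |
| amber | 40.0 | 28.8 | 34.7 |
| amber | 50.0 | 27.5 | 33.4 |
| amber | 80.0 | 27.7 | 33.2 |

(readings scatter by 0.5 percentage points)

- ratio of target to isomer of the product at 12 s
- ratio of target to isomer of the product at 5.0 min
- ratio of target to isomer of the product at 2.0 h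

- the numbers in the tables scatter by 0.5 percentage points (one standard deviation)

At 50.0 min the seen share p + e was 47.1 % in the teal run and 60.9 % in the amber run, yet the quotient p/e, which contains no u, read 0.847 and 0.823. So I carried that quotient, the plateau ratio, target over isomer of the product once both readings stand still, and bracketed it. Taken singly, teal pairs ran from 0.800 at 25.0 min to 0.855 at 80.0 min. Summing each run narrowed this:

teal: 0.838
violet: 0.833
amber: 0.834
pooled: 0.835

I committed the pooled reading to 2.0 h, but the bracket said nothing of 12 s or 5.0 min, which lie before the first reading at 10.0 min.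

The forecast gave 0.835 at 2.0 h, inside the span of my single teal pairs , and 0.84 at 5.0 min. For 12 s it gave 0.84, between 0.2 and 4, saying: “The ratio is then kinetic and the data say nothing about it”.

The flask gave 5.99 at 12 s, above the forecast's high end, then 0.855 at 5.0 min and 0.833 at 2.0 h, beside my plateau ratio of 0.835; target and isomer of the product stood level at 1.97 min.

    target ⇌ isomer of the product (K = 1.20, k = 0.0360 /s)
    substrate + catalyst → catalyst + intermediate (k = 13.0 /M/s)
    target → over-reaction product (k = 2.00 × 10⁻⁵ /s)
    reagent + catalyst + intermediate ⇌ catalyst + target (K = 0.820 /M, k = 0.350 /M²/s)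

A neighbouring flask with 4.50 equiv of reagent ended with 38.0 % of the substrate charged as isomer of the product, against 25.6 % in this flask. The plateau ratio turned that neighbour's isomer into 31.7 % of target, its ratio stood at 0.833, and that neighbour held 31.7 % of target.

Readings and results are calculated from invented constants, and the scatter is random.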